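**Plan**
1. Numbering follows the prostanoids: C1 is the ester carbon, the ring is C8–C12, Br sits on C10 and the acetate on C12. Retrosynthetic cuts, in order: the O–acetyl bond, C6–C7, C7–C8, the ring bond C9–C10, C10=C11 and C12–C13.
2. Enabling feature: in the cyclopentenone ring C8–C9–C10–C11–C12, C10 carries both Br and the bond to the carbonyl carbon C9, and is joined through C11 to the quaternary carbinol C12. A C11=C10Br2 unit can therefore give up one bromine for lithium and keep the other, with the acyl carbon C9 waiting on the C8 arm.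
3. Forward: the only ring is closed at C9–C10 by intramolecular acylation of a 1-bromo-1-lithioalkene with a Weinreb amide. The C1–C7 chain is then joined at C8 by formylation, (Z)-triflation and Stille coupling.
4. Stereochemistry: C12 comes from (S)-malic acid by alkylation of its pivalaldehyde acetal anti to tert-butyl. 14Z comes from (Z)-oct-2-en-1-ol, 7Z from a lithium-chelated (Z)-enol triflate coupled with retention, and 5E from syn hydrostannation.

Key step: step 9

Remark: compounds with new stereocentres of no consequence (12, F3, F4, F6) are drawn with those centres open.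

**Step 1**
Reactants: 1 (S)-malic acid
Product: 2 [(2S,4S)-2-tert-butyl-5-oxo-1,3-dioxolan-4-yl]acetic acid (cis)
Conditions: t-BuCHO, TsOH·H2O (cat.), H2SO4 (cat.), pentane, reflux (Dean–Stark); recrystallisation
Reagents that add atoms: pivalaldehyde, CC(C)(C)C=O
Why: Acid-catalysed acetalisation of the α-hydroxy acid unit (Seebach dioxolanone formation) should give, under thermodynamic control and after crystallisation, the cis acetal, whose new acetal centre is set by the malic acid centre.

**Step 2**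
Reactants: 3 (Z)-oct-2-en-1-ol
Product: 4 (Z)-1-bromooct-2-ene
Conditions: CBr4, PPh3, CH2Cl2, 0 °C
Reagents that add atoms: carbon tetrabromide, BrC(Br)(Br)Br
Why: Appel bromination displaces the primary oxyphosphonium group by SN2, so the Z alkene should be kept.

**Step 3**
Reactants: 2 [(2S,4S)-2-tert-butyl-5-oxo-1,3-dioxolan-4-yl]acetic acid; 4 (Z)-1-bromooct-2-ene
Product: 5 [(2S,4S)-2-tert-butyl-4-[(2Z)-oct-2-en-1-yl]-5-oxo-1,3-dioxolan-4-yl]acetic acid (octenyl trans to tert-butyl)
Conditions: LiN(SiMe3)2 (2.1 equiv), THF, −78 °C; then 4, −78 → −20 °C; aq. HCl work-up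
Reagents that add atoms: none
Why: Seebach self-regeneration of stereocentres: after double deprotonation the allylic bromide should attack the ring carbon anti to the tert-butyl group, so the octenyl group takes the place of the hydrogen and the quaternary carbinol centre (C12) is set with retention.

**Step 4**
Reactants: 5 [(2S,4S)-2-tert-butyl-4-[(2Z)-oct-2-en-1-yl]-5-oxo-1,3-dioxolan-4-yl]acetic acid
Product: 6 (4S)-4-hydroxy-4-[(2Z)-oct-2-en-1-yl]oxolan-2-one
Conditions: LiBH4, THF, 0 °C → rt; then 2 M HCl, rt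
Reagents that add atoms: none
Why: LiBH4 should reduce the activated acetal-lactone carbonyl (not the lithium carboxylate) to the primary alcohol with loss of the pivalaldehyde auxiliary, and acidification closes the γ-lactone onto the free acid without touching the carbinol centre.

**Step 5**
Reactants: 6 (4S)-4-hydroxy-4-[(2Z)-oct-2-en-1-yl]oxolan-2-one
Product: 7 (4S)-4-[(2Z)-oct-2-en-1-yl]-4-[(triethylsilyl)oxy]oxolan-2-one
Conditions: Et3SiOTf, 2,6-lutidine, CH2Cl2, −78 → 0 °C
Reagents that add atoms: triethylsilyl trifluoromethanesulfonate, CC[Si](CC)(CC)OS(=O)(=O)C(F)(F)F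
Why: Silylation of a hindered tertiary alcohol with the silyl triflate and 2,6-lutidine is standard and protects the C12 oxygen for the organolithium and enolate steps.

**Step 6**
Reactants: 7 (4S)-4-[(2Z)-oct-2-en-1-yl]-4-[(triethylsilyl)oxy]oxolan-2-one
Product: 8 (3S,5Z)-3-(hydroxymethyl)-N-methoxy-N-methyl-3-[(triethylsilyl)oxy]undec-5-enamide
Conditions: MeNH(OMe)·HCl, AlMe3, CH2Cl2, 0 °C → rt; aq. potassium sodium tartrate
Reagents that add atoms: N,O-dimethylhydroxylamine hydrochloride, CNOC.Cl
Why: Weinreb aminolysis of a lactone with the aluminium amide made from AlMe3 and the amine hydrochloride should open the ring to the hydroxy amide, which is oxidised at once to forestall relactonisation.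

**Step 7**
Reactants: 8 (3S,5Z)-3-(hydroxymethyl)-N-methoxy-N-methyl-3-[(triethylsilyl)oxy]undec-5-enamide
Product: 9 (3S,5Z)-3-formyl-N-methoxy-N-methyl-3-[(triethylsilyl)oxy]undec-5-enamide
Conditions: Dess–Martin periodinane, CH2Cl2, 0 °C → rt
Reagents that add atoms: none
Why: Dess–Martin oxidation of the primary alcohol should give the aldehyde, which has no α-hydrogen and cannot epimerise.

**Step 8**
Reactants: 9 (3S,5Z)-3-formyl-N-methoxy-N-methyl-3-[(triethylsilyl)oxy]undec-5-enamide
Product: 10 (3S,5Z)-3-(2,2-dibromoethenyl)-N-methoxy-N-methyl-3-[(triethylsilyl)oxy]undec-5-enamide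
Conditions: CBr4, PPh3, Zn, CH2Cl2, rt; then 9, 0 °C → rt
Reagents that add atoms: carbon tetrabromide, BrC(Br)(Br)Br
Why: Ramirez (Corey–Fuchs) dibromo-olefination with the ylide made from CBr4, PPh3 and Zn should convert the hindered aldehyde into the 1,1-dibromoalkene, which brings in C10 with both bromines.

**Step 9**
Reactants: 10 (3S,5Z)-3-(2,2-dibromoethenyl)-N-methoxy-N-methyl-3-[(triethylsilyl)oxy]undec-5-enamide
Product: 13 (4S)-2-bromo-4-[(2Z)-oct-2-en-1-yl]-4-[(triethylsilyl)oxy]cyclopent-2-en-1-one, via lithium bromo carbenoid 11 (not isolated), via lithium hemiaminal chelate 12 (not isolated)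
Conditions: n-BuLi (1.05 equiv), THF/Et2O/pentane 4:1:1, −110 °C; then −78 °C; AcOH, −78 °C
Reagents that add atoms: none
Why: Proposed new method: bromine–lithium exchange at −110 °C should turn the 1,1-dibromoalkene into the 1-bromo-1-lithioalkene 11, whose C–Li carbon (C10) adds to the Weinreb amide carbonyl (C9) to give the lithium-chelated hemiaminal 12, and the acidic quench releases the α-bromoenone, so that one bromine makes the bond and the other stays on C10. The closest known reaction types are the Parham cyclisation of vinyllithiums onto Weinreb amides and the intermolecular trapping of alkoxy-substituted 1-bromo-1-lithioalkenes by carbonyl electrophiles below −100 °C. The cyclopentenone ring (C8–C12) closes in the 5-exo-trig mode at the amide C=O. No stereocentre is created in 13 (the hemiaminal carbon of 12 is lost on collapse) and C12 is not touched. The step needs exchange of the bromine cis to C12 in preference to the trans bromine, to addition of n-BuLi to the amide and to deprotonation at C8; exchange at the hindered cis bromine relieves strain and is assisted by the silyloxy and amide oxygens, only this carbenoid can reach C9, and it is the one slower to undergo Fritsch–Buttenberg–Wiechell rearrangement because an alkyl group and not hydrogen stands anti to its bromine. One equivalent of n-BuLi and the ketone masked in 12 guard against a second exchange or addition.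

**Step 10**
Reactants: 13 (4S)-2-bromo-4-[(2Z)-oct-2-en-1-yl]-4-[(triethylsilyl)oxy]cyclopent-2-en-1-one
Product: 15 (Z)-{(5R)-3-bromo-5-[(2Z)-oct-2-en-1-yl]-2-oxo-5-[(triethylsilyl)oxy]cyclopent-3-en-1-ylidene}methyl trifluoromethanesulfonate, via lithium hydroxymethylene enolate 14 (not isolated)
Conditions: LiN(SiMe3)2, THF, −78 °C; HCO2CH2CF3, −78 °C; then 2-[N,N-bis(trifluoromethylsulfonyl)amino]-5-chloropyridine, −78 → 0 °C
Reagents that add atoms: 2,2,2-trifluoroethyl formate, O=COCC(F)(F)F; 2-[N,N-bis(trifluoromethylsulfonyl)amino]-5-chloropyridine (Comins' reagent), FC(F)(F)S(=O)(=O)N(c1ccc(Cl)cn1)S(=O)(=O)C(F)(F)F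
Why: Kinetic deprotonation at the only enolisable carbon (C8) and Claisen formylation should give the lithium chelate 14 with its exocyclic oxygen held syn to the ring carbonyl and away from the quaternary C12, so that triflation at this less hindered oxygen gives the (Z)-enol triflate, the enolate being kept at −78 °C to avoid β-elimination of the silyloxy group.

**Step 11**
Reactants: 16 methyl hex-5-ynoate
Product: 17 methyl (5E)-6-(tributylstannyl)hex-5-enoate
Conditions: Bu3SnH, Pd2(dba)3 (cat.), Cy3P·HBF4 (cat.), i-Pr2NEt (cat.), CH2Cl2, 0 °C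
Reagents that add atoms: tributyltin hydride, CCCC[SnH](CCCC)CCCC
Why: Palladium-catalysed syn hydrostannation of the terminal alkyne with a bulky phosphine should place tin on the terminal carbon and give the (E)-alkenylstannane.

**Step 12**
Reactants: 15 (Z)-{(5R)-3-bromo-5-[(2Z)-oct-2-en-1-yl]-2-oxo-5-[(triethylsilyl)oxy]cyclopent-3-en-1-ylidene}methyl trifluoromethanesulfonate; 17 methyl (5E)-6-(tributylstannyl)hex-5-enoate
Product: 18 methyl (5E,7Z)-7-{(5R)-3-bromo-5-[(2Z)-oct-2-en-1-yl]-2-oxo-5-[(triethylsilyl)oxy]cyclopent-3-en-1-ylidene}hept-5-enoate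
Conditions: Pd2(dba)3 (cat.), AsPh3 (cat.), NMP, rt, dark
Reagents that add atoms: none
Why: Stille coupling with retention at both partners should join C6 to C7 and fix the 5E,7Z diene, because zerovalent palladium is expected to insert into the vinylogous acyl triflate far faster than into the α-bromoenone C–Br bond at room temperature.

**Step 13**
Reactants: 18 methyl (5E,7Z)-7-{(5R)-3-bromo-5-[(2Z)-oct-2-en-1-yl]-2-oxo-5-[(triethylsilyl)oxy]cyclopent-3-en-1-ylidene}hept-5-enoate
Product: 19 methyl (5E,7Z)-7-{(5R)-3-bromo-5-hydroxy-5-[(2Z)-oct-2-en-1-yl]-2-oxocyclopent-3-en-1-ylidene}hept-5-enoate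
Conditions: HF·pyridine, pyridine, THF, 0 °C → rt
Reagents that add atoms: none
Why: Buffered HF·pyridine should cleave the tertiary triethylsilyl ether without the base that the cross-conjugated dienone and its Z geometry would not tolerate.

**Step 14**
Reactants: 19 methyl (5E,7Z)-7-{(5R)-3-bromo-5-hydroxy-5-[(2Z)-oct-2-en-1-yl]-2-oxocyclopent-3-en-1-ylidene}hept-5-enoate
Product: 20 methyl (5E,7Z)-7-{(5R)-5-(acetyloxy)-3-bromo-5-[(2Z)-oct-2-en-1-yl]-2-oxocyclopent-3-en-1-ylidene}hept-5-enoate
Conditions: Ac2O, DMAP (cat.), pyridine, rt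
Reagents that add atoms: acetic anhydride, CC(=O)OC(C)=O
Why: DMAP-catalysed acetylation of the tertiary alcohol, the usual last step for prostanoids of this family, should give the target without touching the stereocentre or the alkene geometries.

**Compound list**
1 | (S)-malic acid | OC(=O)C[C@H](O)C(=O)O | starting material
2 | [(2S,4S)-2-tert-butyl-5-oxo-1,3-dioxolan-4-yl]acetic acid | OC(=O)C[C@@H]1O[C@H](C(C)(C)C)OC1=O | intermediate
3 | (Z)-oct-2-en-1-ol | CCCCC/C=C\CO | starting material
4 | (Z)-1-bromooct-2-ene | CCCCC/C=C\CBr | intermediate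
5 | [(2S,4S)-2-tert-butyl-4-[(2Z)-oct-2-en-1-yl]-5-oxo-1,3-dioxolan-4-yl]acetic acid | CCCCC/C=C\C[C@@]1(CC(=O)O)O[C@H](C(C)(C)C)OC1=O | intermediate
6 | (4S)-4-hydroxy-4-[(2Z)-oct-2-en-1-yl]oxolan-2-one | CCCCC/C=C\C[C@@]1(O)COC(=O)C1 | intermediate
7 | (4S)-4-[(2Z)-oct-2-en-1-yl]-4-[(triethylsilyl)oxy]oxolan-2-one | CCCCC/C=C\C[C@@]1(O[Si](CC)(CC)CC)COC(=O)C1 | intermediate
8 | (3S,5Z)-3-(hydroxymethyl)-N-methoxy-N-methyl-3-[(triethylsilyl)oxy]undec-5-enamide | CCCCC/C=C\C[C@@](CC(=O)N(C)OC)(O[Si](CC)(CC)CC)CO | intermediate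
9 | (3S,5Z)-3-formyl-N-methoxy-N-methyl-3-[(triethylsilyl)oxy]undec-5-enamide | CCCCC/C=C\C[C@@](CC(=O)N(C)OC)(O[Si](CC)(CC)CC)C=O | intermediate
10 | (3S,5Z)-3-(2,2-dibromoethenyl)-N-methoxy-N-methyl-3-[(triethylsilyl)oxy]undec-5-enamide | CCCCC/C=C\C[C@@](CC(=O)N(C)OC)(O[Si](CC)(CC)CC)C=C(Br)Br | intermediate
11 | [(1E,3S,5Z)-1-bromo-3-{2-[methoxy(methyl)amino]-2-oxoethyl}-3-[(triethylsilyl)oxy]undeca-1,5-dien-1-yl]lithium (lithium cis to the quaternary carbon) | CCCCC/C=C\C[C@@](CC(=O)N(C)OC)(O[Si](CC)(CC)CC)/C=C(/Br)[Li] | intermediate (not isolated)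
12 | lithium (4S)-2-bromo-1-[methoxy(methyl)amino]-4-[(2Z)-oct-2-en-1-yl]-4-[(triethylsilyl)oxy]cyclopent-2-en-1-olate (configuration at C1 open) | CCCCC/C=C\C[C@@]1(O[Si](CC)(CC)CC)C=C(Br)C(O[Li])(N(C)OC)C1 | intermediate (not isolated)
13 | (4S)-2-bromo-4-[(2Z)-oct-2-en-1-yl]-4-[(triethylsilyl)oxy]cyclopent-2-en-1-one | CCCCC/C=C\C[C@@]1(O[Si](CC)(CC)CC)C=C(Br)C(=O)C1 | intermediate
14 | lithium (Z)-{(5R)-3-bromo-5-[(2Z)-oct-2-en-1-yl]-2-oxo-5-[(triethylsilyl)oxy]cyclopent-3-en-1-ylidene}methanolate | CCCCC/C=C\C[C@@]1(O[Si](CC)(CC)CC)C=C(Br)C(=O)/C1=C\O[Li] | intermediate (not isolated)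
15 | (Z)-{(5R)-3-bromo-5-[(2Z)-oct-2-en-1-yl]-2-oxo-5-[(triethylsilyl)oxy]cyclopent-3-en-1-ylidene}methyl trifluoromethanesulfonate | CCCCC/C=C\C[C@@]1(O[Si](CC)(CC)CC)C=C(Br)C(=O)/C1=C\OS(=O)(=O)C(F)(F)F | intermediate
16 | methyl hex-5-ynoate | COC(=O)CCCC#C | starting material
17 | methyl (5E)-6-(tributylstannyl)hex-5-enoate | COC(=O)CCC/C=C/[Sn](CCCC)(CCCC)CCCC | intermediate
18 | methyl (5E,7Z)-7-{(5R)-3-bromo-5-[(2Z)-oct-2-en-1-yl]-2-oxo-5-[(triethylsilyl)oxy]cyclopent-3-en-1-ylidene}hept-5-enoate | CCCCC/C=C\C[C@@]1(O[Si](CC)(CC)CC)C=C(Br)C(=O)/C1=C\C=C\CCCC(=O)OC | intermediate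
19 | methyl (5E,7Z)-7-{(5R)-3-bromo-5-hydroxy-5-[(2Z)-oct-2-en-1-yl]-2-oxocyclopent-3-en-1-ylidene}hept-5-enoate | CCCCC/C=C\C[C@@]1(O)C=C(Br)C(=O)/C1=C\C=C\CCCC(=O)OC | intermediate
20 | methyl (5E,7Z)-7-{(5R)-5-(acetyloxy)-3-bromo-5-[(2Z)-oct-2-en-1-yl]-2-oxocyclopent-3-en-1-ylidene}hept-5-enoate | CCCCC/C=C\C[C@@]1(OC(C)=O)C=C(Br)C(=O)/C1=C\C=C\CCCC(=O)OC | target

**Step count and risks**
Total step count: 14. Longest linear sequence: 12 steps (steps 1, 3–10 and 12–14, from (S)-malic acid).

Steps most likely to fail: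

Step 9 (Proposed new method). Exchange may take place at the bromine trans to C12, giving a carbenoid that cannot cyclise and rearranges to the alkyne on warming. n-BuLi may also add to the amide, or the carbenoid may be lost by α-elimination before ring closure. The fallback uses known chemistry only; it sets out from 10 and returns at 13. Palladium-catalysed hydrogenolysis of the trans bromine of 10 (Bu3SnH, Pd(PPh3)4) gives (3S,5Z)-3-[(Z)-2-bromoethenyl]-N-methoxy-N-methyl-3-[(triethylsilyl)oxy]undec-5-enamide F1. t-BuLi (2 equiv, THF, −78 °C) then effects an ordinary Parham cyclisation onto the Weinreb amide to give (4S)-4-[(2Z)-oct-2-en-1-yl]-4-[(triethylsilyl)oxy]cyclopent-2-en-1-one F2. Nucleophilic epoxidation (H2O2, NaOH, MeOH, 0 °C) touches only the enone and gives 4-[(2Z)-oct-2-en-1-yl]-4-[(triethylsilyl)oxy]-6-oxabicyclo[3.1.0]hexan-2-one F3. MgBr2·OEt2 opens the epoxide at the carbon next to the carbonyl to give 2-bromo-3-hydroxy-4-[(2Z)-oct-2-en-1-yl]-4-[(triethylsilyl)oxy]cyclopentan-1-one F4, and MsCl with Et3N dehydrates this to 13.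

Step 10. The silyloxy group may be lost from the lithium enolate by β-elimination, sulfonylation may occur at the ring oxygen, or the Z geometry may erode. The fallback sets out from 13 and returns at 18; it replaces coupling at a formyl-derived triflate by aldol condensation and makes steps 11 and 12 unnecessary. Methyl 5-oxopentanoate and Ph3P=CHCHO give methyl (5E)-7-oxohept-5-enoate F5. The dibutylboron enolate of 13 (Bu2BOTf, i-Pr2NEt, CH2Cl2, −78 °C) adds to it to give methyl (5E)-7-{3-bromo-5-[(2Z)-oct-2-en-1-yl]-2-oxo-5-[(triethylsilyl)oxy]cyclopent-3-en-1-yl}-7-hydroxyhept-5-enoate F6. Mesylation and elimination (MsCl, Et3N; then DBU) should give 18 together with its 7E isomer, which is removed by chromatography; control of the C7 geometry then rests on this separation.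

Step 12. Palladium may insert into the C–Br bond in competition with the triflate, or the exocyclic alkene may isomerise from Z to E under palladium catalysis. The fallback sets out from 15 and returns at 18 without palladium. NaI in acetone exchanges the triflate for iodide by addition–elimination to give (4R,5Z)-2-bromo-5-(iodomethylidene)-4-[(2Z)-oct-2-en-1-yl]-4-[(triethylsilyl)oxy]cyclopent-2-en-1-one F7. Copper thiophene-2-carboxylate, Cu(O2CC4H3S), in NMP at 0 °C then couples this iodide with stannane 17 (Liebeskind coupling) to give 18; the α-bromoenone is inert to the monovalent copper carboxylate.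

**Further compounds**
F1 | step 9 | (3S,5Z)-3-[(Z)-2-bromoethenyl]-N-methoxy-N-methyl-3-[(triethylsilyl)oxy]undec-5-enamide | CCCCC/C=C\C[C@@](CC(=O)N(C)OC)(O[Si](CC)(CC)CC)/C=C\Br
F2 | step 9 | (4S)-4-[(2Z)-oct-2-en-1-yl]-4-[(triethylsilyl)oxy]cyclopent-2-en-1-one | CCCCC/C=C\C[C@@]1(O[Si](CC)(CC)CC)C=CC(=O)C1
F3 | step 9 | 4-[(2Z)-oct-2-en-1-yl]-4-[(triethylsilyl)oxy]-6-oxabicyclo[3.1.0]hexan-2-one (epoxide configuration open) | CCCCC/C=C\C[C@@]1(O[Si](CC)(CC)CC)C2OC2C(=O)C1
F4 | step 9 | 2-bromo-3-hydroxy-4-[(2Z)-oct-2-en-1-yl]-4-[(triethylsilyl)oxy]cyclopentan-1-one (C2 and C3 configuration open) | CCCCC/C=C\C[C@@]1(O[Si](CC)(CC)CC)C(O)C(Br)C(=O)C1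
F5 | step 10 | methyl (5E)-7-oxohept-5-enoate | COC(=O)CCC/C=C/C=O
F6 | step 10 | methyl (5E)-7-{3-bromo-5-[(2Z)-oct-2-en-1-yl]-2-oxo-5-[(triethylsilyl)oxy]cyclopent-3-en-1-yl}-7-hydroxyhept-5-enoate (two new centres open) | CCCCC/C=C\C[C@@]1(O[Si](CC)(CC)CC)C=C(Br)C(=O)C1C(O)/C=C/CCCC(=O)OC
F7 | step 12 | (4R,5Z)-2-bromo-5-(iodomethylidene)-4-[(2Z)-oct-2-en-1-yl]-4-[(triethylsilyl)oxy]cyclopent-2-en-1-one | CCCCC/C=C\C[C@@]1(O[Si](CC)(CC)CC)C=C(Br)C(=O)/C1=C\I
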